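**Retrosynthetic overview**
- Peniophorin ⇐ its tri-O-methyl ether, unmasked by one global O-demethylation at the end.
- Lactone ring (formed last): a mono-O-methyl terphenylquinone is O-acylated with a 4-methoxyphenylacetyl unit and closed by intramolecular Knoevenagel condensation onto the neighbouring quinone carbonyl. The single free enol OH decides which aryl ends up at C-4 and which at C-7.
- Quinone ring (formed second): methoxide-triggered lactone-to-carbocycle Claisen (Dieckmann) reorganisation of an O-methylated 4-aryl-6-benzylidene-pyran-2,5-dione.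
- Pyrandione ring (formed first, a temporary tether): head-to-tail union of two different arylpyruvate units (enolate of methyl phenylpyruvate plus acetonide-activated 4-methoxyphenylpyruvic acid) by acyl transfer and Claisen C–C bond formation, with O-methylation in the same flask to label the anisyl-side oxygen.
- Building blocks: 4-hydroxyphenylpyruvic acid, phenylpyruvic acid, 4-methoxyphenylacetyl chloride.

Assumption: the target SMILES has no stereocentre and no stereogenic double bond, so peniophorin is achiral and is made exactly as drawn; only double-bond geometries of intermediates are specified.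

**Route**

Step 1
Reactants: 1 4-hydroxyphenylpyruvic acid
Product: 2 (Z)-5-(4-hydroxybenzylidene)-2,2-dimethyl-1,3-dioxolan-4-one
Conditions: Me2C(OMe)2 (3 equiv), TsOH·H2O (cat.), THF, 40 °C
Reagents that add atoms: 2,2-dimethoxypropane, COC(C)(C)OC
Why: Acid-catalysed acetonide formation (transacetalisation) ties the carboxylic acid and the enol OH of the largely enolised arylpyruvic acid into a 1,3-dioxolan-4-one, as α-hydroxy acids do, which masks the ketone and activates the carboxyl while the phenol stays free; the Z geometry is that of the stable enol.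

Step 2
Reactants: 2 (Z)-5-(4-hydroxybenzylidene)-2,2-dimethyl-1,3-dioxolan-4-one
Product: 3 (Z)-5-(4-methoxybenzylidene)-2,2-dimethyl-1,3-dioxolan-4-one
Conditions: MeI, K2CO3 (anhydrous), acetone, 40 °C
Reagents that add atoms: iodomethane, CI
Why: Williamson ether synthesis on the only acidic OH; anhydrous carbonate is not nucleophilic enough to open the dioxolanone, and the phenoxide further deactivates its carbonyl while it is present.

Step 3
Reactants: 4 phenylpyruvic acid
Product: 5 methyl phenylpyruvate (methyl 2-oxo-3-phenylpropanoate, largely the Z enol)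
Conditions: MeOH, H2SO4 (cat.), 50 °C
Reagents that add atoms: methanol, CO
Why: Fischer esterification of an α-keto acid, whose carboxyl is activated by the adjacent carbonyl; the ester crystallises as its enol.

Step 4
Reactants: 5 methyl phenylpyruvate; 3 (Z)-5-(4-methoxybenzylidene)-2,2-dimethyl-1,3-dioxolan-4-one
Product: 8 (6Z)-6-benzylidene-3-methoxy-4-(4-methoxyphenyl)-2H-pyran-2,5(6H)-dione, via enol ester 6 (not isolated), via pyrandione 7 (not isolated)
Conditions: KN(SiMe3)2 (1.0 equiv), THF, −78 °C; add 3, −78 °C → rt; then Me2SO4, DMF, rt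
Reagents that add atoms: dimethyl sulfate, COS(=O)(=O)OC
Why: Proposed new method: the delocalised potassium enolate of 5 should O-acylate the activated enol-lactone carbonyl of 3 (closest known reaction: opening of 5-arylidene-1,3-dioxolan-4-ones by ester enolates in pulvinone synthesis), the hemiketal alkoxide then ejects acetone to unveil the enolate of the second arylpyruvate unit in 6, whose carbon closes onto the methyl ester in a 6-exo-trig Dieckmann (Claisen) condensation (closest known reaction: base-induced cyclisation of enol esters to pulvinones and grevillins) to give 7 as its potassium salt, the released methoxide being consumed by this acidic enol so that no rearrangement occurs yet, and the hard electrophile Me2SO4 O-methylates the vinylogous carboxylate at its unhindered oxygen (alkylation at its other oxygen terminus would lead to the same quinone in step 5); the Z benzylidene geometry comes from the Z enolate of 5.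

Step 5
Reactants: 8 (6Z)-6-benzylidene-3-methoxy-4-(4-methoxyphenyl)-2H-pyran-2,5(6H)-dione
Product: 10 2-hydroxy-5-methoxy-6-(4-methoxyphenyl)-3-phenyl-1,4-benzoquinone, via ring-opened methyl ester 9 (not isolated)
Conditions: NaOMe (3 equiv), anhydrous MeOH–THF, 0 °C → rt; then cold 1 M HCl
Reagents that add atoms: none
Why: Methoxide opens the enol lactone to ester 9, whose α-diketone enolate carbon re-closes onto the new methyl ester in a Dieckmann (Claisen) condensation, the same reaction type as the grevillin-to-terphenylquinone rearrangement, and tautomerisation gives the hydroxyquinone as a stable vinylogous carboxylate; the methyl ether cannot migrate and stays on the oxygen next to the anisyl-bearing carbon.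

Step 6
Reactants: 10 2-hydroxy-5-methoxy-6-(4-methoxyphenyl)-3-phenyl-1,4-benzoquinone; 11 4-methoxyphenylacetyl chloride
Product: 13 5-methoxy-3,4-bis(4-methoxyphenyl)-7-phenyl-1-benzofuran-2,6-dione, via quinonyl arylacetate 12 (not isolated)
Conditions: Et3N (3 equiv), DMAP (cat.), CH2Cl2, 0 °C → rt; then DBU (cat.), 40 °C
Reagents that add atoms: none
Why: O-Acylation of the single enolic OH (reversible under DMAP, so any ester on the tautomeric oxygen funnels back) is followed by a 5-exo-trig intramolecular Knoevenagel condensation (Perkin–Oglialoro-type lactone annulation) of the arylacetate carbanion onto the only carbonyl adjacent to the acylated oxygen and E1cB dehydration to the conjugated quinone methide lactone, so phenyl must end at C-7 and the anisyl group at C-4.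

Step 7
Reactants: 13 5-methoxy-3,4-bis(4-methoxyphenyl)-7-phenyl-1-benzofuran-2,6-dione
Product: 14 peniophorin (5-hydroxy-3,4-bis(4-hydroxyphenyl)-7-phenyl-1-benzofuran-2,6-dione)
Conditions: BBr3 (8 equiv), CH2Cl2, −78 °C → rt; then H2O
Reagents that add atoms: none
Why: Lewis-acid ether cleavage with BBr3 removes the two anisole methyls and the vinylogous-ester methyl at O-5 in one operation, while the lactone oxygen sits on sp2 carbon and cannot be opened by bromide in an SN2 sense; no stereocentre is involved.

**Compound list**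
1 | 4-hydroxyphenylpyruvic acid | O=C(O)C(=O)Cc1ccc(O)cc1 | starting material
2 | (Z)-5-(4-hydroxybenzylidene)-2,2-dimethyl-1,3-dioxolan-4-one | O=C1OC(C)(C)O/C1=C\c2ccc(O)cc2 | intermediate
3 | (Z)-5-(4-methoxybenzylidene)-2,2-dimethyl-1,3-dioxolan-4-one | O=C1OC(C)(C)O/C1=C\c2ccc(OC)cc2 | intermediate
4 | phenylpyruvic acid | O=C(O)C(=O)Cc1ccccc1 | starting material
5 | methyl phenylpyruvate | COC(=O)C(=O)Cc1ccccc1 | intermediate
6 | methyl (2Z)-2-{[(2Z)-2-hydroxy-3-(4-methoxyphenyl)prop-2-enoyl]oxy}-3-phenylprop-2-enoate (present as its potassium enolate) | COC(=O)/C(=C/c1ccccc1)OC(=O)/C(O)=C/c1ccc(OC)cc1 | intermediate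
7 | (6Z)-6-benzylidene-3-hydroxy-4-(4-methoxyphenyl)-2H-pyran-2,5(6H)-dione (present as its potassium salt) | O=C1O/C(=C\c2ccccc2)C(=O)C(c2ccc(OC)cc2)=C1O | intermediate
8 | (6Z)-6-benzylidene-3-methoxy-4-(4-methoxyphenyl)-2H-pyran-2,5(6H)-dione | O=C1O/C(=C\c2ccccc2)C(=O)C(c2ccc(OC)cc2)=C1OC | intermediate
9 | methyl (2E)-2-methoxy-3-(4-methoxyphenyl)-4,5-dioxo-6-phenylhex-2-enoate (present as its enolate) | COC(=O)/C(OC)=C(/c1ccc(OC)cc1)C(=O)C(=O)Cc1ccccc1 | intermediate
10 | 2-hydroxy-5-methoxy-6-(4-methoxyphenyl)-3-phenyl-1,4-benzoquinone | O=C1C(O)=C(c2ccccc2)C(=O)C(OC)=C1c1ccc(OC)cc1 | intermediate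
11 | 4-methoxyphenylacetyl chloride | COc1ccc(CC(=O)Cl)cc1 | starting material
12 | 4-methoxy-5-(4-methoxyphenyl)-3,6-dioxo-2-phenylcyclohexa-1,4-dien-1-yl (4-methoxyphenyl)acetate | O=C1C(OC(=O)Cc2ccc(OC)cc2)=C(c2ccccc2)C(=O)C(OC)=C1c1ccc(OC)cc1 | intermediate
13 | 5-methoxy-3,4-bis(4-methoxyphenyl)-7-phenyl-1-benzofuran-2,6-dione | O=C1OC2=C(c3ccccc3)C(=O)C(OC)=C(c3ccc(OC)cc3)C2=C1c1ccc(OC)cc1 | intermediate
14 | peniophorin | O=C1OC2=C(c3ccccc3)C(=O)C(O)=C(c3ccc(O)cc3)C2=C1c1ccc(O)cc1 | target

**Step count**
Total steps: 7. Longest linear sequence: 6 (steps 1, 2, 4, 5, 6, 7, from compound 1).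

**Steps most likely to fail, with fallbacks**

Step 4. The enolate of 5 is ambident (C- against O-acylation), the Dieckmann closure by a stabilised enolate may be slow, and the methylation may not be clean, so 8 could be obtained in low yield. The fallback sets out from 3 and 5 and gives up the O-methyl label. The union is run as in step 4, but instead of methylating, excess NaOMe in MeOH is added so that both the O- and the C-acylation manifolds converge on the unsymmetrical terphenylquinone 2,5-dihydroxy-3-(4-methoxyphenyl)-6-phenyl-1,4-benzoquinone F1. F1 is condensed with one equivalent of 11 (Et3N, DMAP, then DBU) to give two regioisomeric lactones, the wanted 5-hydroxy-3,4-bis(4-methoxyphenyl)-7-phenyl-1-benzofuran-2,6-dione F2 and its isomer 5-hydroxy-3,7-bis(4-methoxyphenyl)-4-phenyl-1-benzofuran-2,6-dione F3. These are separated by chromatography and assigned by HMBC and NOE. F2 is demethylated with BBr3 under the conditions of step 7, and the route is rejoined at 14.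

Step 6. The vinylogous anhydride 12 may hydrolyse or scramble faster than it cyclises, and 13 is an electrophile that may not tolerate the amine bases. The fallback sets out from 10 and makes the C–C bond before the C–O bond. The lithium anion of 4-methoxyphenylacetonitrile (LiN(SiMe3)2, 2.2 equiv, THF, −78 °C → 0 °C) is added to the C-1 carbonyl of 10, the only carbonyl that is not part of the oxido-enone anion. Acid-induced dehydration gives the Knoevenagel product (2Z)-[2-hydroxy-5-methoxy-6-(4-methoxyphenyl)-4-oxo-3-phenylcyclohexa-2,5-dien-1-ylidene](4-methoxyphenyl)acetonitrile F4. Its neighbouring enol OH adds to the nitrile in a Pinner-type closure to give the iminolactone 2-imino-5-methoxy-3,4-bis(4-methoxyphenyl)-7-phenyl-1-benzofuran-6(2H)-one F5. Hydrolysis with aqueous HCl rejoins the route at 13.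

Step 7. The quinone methide lactone may not survive excess BBr3, or the demethylation may stop short. The fallback sets out from 13 and masks the electrophilic chromophore by reduction during deprotection. Reduction with Na2S2O4 in aqueous THF gives the colourless aromatic leuco lactone rac-6-hydroxy-5-methoxy-3,4-bis(4-methoxyphenyl)-7-phenyl-1-benzofuran-2(3H)-one F6. BBr3 in CH2Cl2 then gives rac-5,6-dihydroxy-3,4-bis(4-hydroxyphenyl)-7-phenyl-1-benzofuran-2(3H)-one F7. Re-oxidation with air or one equivalent of DDQ erases the racemic C-3 centre and rejoins the route at 14.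

**Further compounds**
F1 | step 4 | 2,5-dihydroxy-3-(4-methoxyphenyl)-6-phenyl-1,4-benzoquinone | O=C1C(O)=C(c2ccccc2)C(=O)C(O)=C1c1ccc(OC)cc1
F2 | step 4 | 5-hydroxy-3,4-bis(4-methoxyphenyl)-7-phenyl-1-benzofuran-2,6-dione | O=C1OC2=C(c3ccccc3)C(=O)C(O)=C(c3ccc(OC)cc3)C2=C1c1ccc(OC)cc1
F3 | step 4 | 5-hydroxy-3,7-bis(4-methoxyphenyl)-4-phenyl-1-benzofuran-2,6-dione | O=C1OC2=C(c3ccc(OC)cc3)C(=O)C(O)=C(c3ccccc3)C2=C1c1ccc(OC)cc1
F4 | step 6 | (2Z)-[2-hydroxy-5-methoxy-6-(4-methoxyphenyl)-4-oxo-3-phenylcyclohexa-2,5-dien-1-ylidene](4-methoxyphenyl)acetonitrile | N#C/C(c1ccc(OC)cc1)=C1\C(O)=C(c2ccccc2)C(=O)C(OC)=C1c1ccc(OC)cc1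
F5 | step 6 | 2-imino-5-methoxy-3,4-bis(4-methoxyphenyl)-7-phenyl-1-benzofuran-6(2H)-one | N=C1OC2=C(c3ccccc3)C(=O)C(OC)=C(c3ccc(OC)cc3)C2=C1c1ccc(OC)cc1
F6 | step 7 | rac-6-hydroxy-5-methoxy-3,4-bis(4-methoxyphenyl)-7-phenyl-1-benzofuran-2(3H)-one | O=C1Oc2c(-c3ccccc3)c(O)c(OC)c(-c3ccc(OC)cc3)c2C1c1ccc(OC)cc1
F7 | step 7 | rac-5,6-dihydroxy-3,4-bis(4-hydroxyphenyl)-7-phenyl-1-benzofuran-2(3H)-one | O=C1Oc2c(-c3ccccc3)c(O)c(O)c(-c3ccc(O)cc3)c2C1c1ccc(O)cc1
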